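Atom labels: ring A = a1 (CO2Me), a2 (Me), a3 (Me), a4 (O-acyl), a5 (Me), a6 (OMe); ring B = b1 (C=O), b2 (Me), b3 (CHO), b4 (OH), b5 (Me), b6 (OH).
Cuts: first the depside bond between the a4 oxygen and the b1 carbonyl, and the a6 O–CH3 bond. Ring A is then taken back to its dihydro (dione) level and cut at a1–a2 and a5–a6, which leaves dimethyl malonate and (E)-4-methylhex-4-en-3-one. The enone C=C goes back to pentan-3-one and acetaldehyde.
Enabling feature: the oxygens on a4 and a6 are 1,3 to each other and a1, next to a6, bears CO2Me, so ring A is the aromatized form of a 2,4-dioxocyclohexane-1-carboxylate. The methyls on a2, a3 and a5 already sit in the acyclic enone.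
Forward order: ring A is the only ring built (closed in step 2, aromatized in step 3). Ring B is bought as atraric acid and receives CHO at b3, its only free CH, then benzyl ethers and a free acid. The halves are joined at the a4 oxygen, the a6 OH is methylated and the benzyl ethers are removed.
Stereochemistry: the target has no stereocentre. The four centres of dihydro ring A arise as a mixture and vanish on aromatization.

Key step: step 2

Remark: the dihydro ring A compound is drawn as its diketo tautomer although it should exist largely as an enol; this affects no step.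

Step 1
Reactants: 1 pentan-3-one; 2 acetaldehyde
Product: 4 (E)-4-methylhex-4-en-3-one, via aldol 3 (not isolated)
Conditions: H2SO4 (cat.), excess 1 as solvent, 2 added slowly, 65 °C, closed vessel
Reagents that add atoms: none
Why: Acid-catalysed crossed aldol condensation: the symmetrical ketone, present in excess, can form only one enol, which should add to the much more electrophilic aldehyde, and aldol 3 should lose water under the same acid to give the conjugated enone with the thermodynamically preferred E geometry (of no consequence later).

Step 2
Reactants: 4 (E)-4-methylhex-4-en-3-one; 5 dimethyl malonate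
Product: 8 methyl 3,5,6-trimethyl-2,4-dioxocyclohexane-1-carboxylate (diastereomers/tautomers), via Michael adduct 6 (not isolated), via sodium enolate 7 (not isolated)
Conditions: NaOMe (1.1 equiv), MeOH, reflux; then aq. HCl, 0 °C
Reagents that add atoms: none
Why: Methoxide deprotonates 5 and the soft, stabilized carbanion adds to the β carbon of 4 (bond a1–a2) to give 6; proton exchange in methanol then makes the enolate at the CH2 of the ethyl ketone available, and this carbon attacks one of the two equivalent ester carbonyls and expels methoxide (bond a5–a6). The closest known reaction type is the tandem Michael–Claisen (Dieckmann-type) condensation of malonates with α,β-unsaturated ketones that gives dimedone and alkyl dihydroresorcylates. Ring A closes in the 6-(enolendo)-exo-trig mode, which is favoured. The four new stereocentres (a1, a2, a3, a5) are under no control and need none, since three of them epimerize through enols and all four become sp2 carbons in step 3. Two selectivities are needed: 1,4- over 1,2-addition, secured by the delocalized nucleophile and the reversibility of carbonyl addition, and closure through the CH2 and not the a3 methine, secured by ring size (six atoms against four). Every event up to the closure is reversible, and the final deprotonation to the vinylogous carboxylate 7 should pull the hindered α,β-dimethyl enone through; acid then liberates 8.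

Step 3
Reactants: 8 methyl 3,5,6-trimethyl-2,4-dioxocyclohexane-1-carboxylate
Product: 11 methyl 2,4-dihydroxy-3,5,6-trimethylbenzoate, via C3 bromide 9 (not isolated), via C1 bromide 10 (not isolated)
Conditions: Br2 (1.0 equiv), AcOH, 15 °C, then 60 °C
Reagents that add atoms: none
Why: Halogenation–dehydrohalogenation aromatization of a dihydroresorcylate: the enol should be brominated first at a5 (9), HBr-mediated transfer of positive bromine should move the halogen to a1 (10), where the neighbouring a2 hydrogen allows loss of HBr, tautomerization of the resulting enedione to the arene makes the sequence irreversible, and nuclear overbromination is excluded because no ring position is free.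

Step 4
Reactants: 12 methyl 2,4-dihydroxy-3,6-dimethylbenzoate (atraric acid)
Product: 14 methyl 5-formyl-2,4-dihydroxy-3,6-dimethylbenzoate, via chloro ether 13 (not isolated)
Conditions: Cl2CHOMe, TiCl4, CH2Cl2, 0 °C to rt; then aq. HCl
Reagents that add atoms: dichloromethyl methyl ether, COC(Cl)Cl; water, O
Why: Rieche formylation: the titanium phenoxide of the electron-rich resorcinol directs the chloro(methoxy)carbenium electrophile to b3, the only unsubstituted ring carbon and ortho to the b4 oxygen, and aqueous acid hydrolyses chloro ether 13 to the aldehyde.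

Step 5
Reactants: 14 methyl 5-formyl-2,4-dihydroxy-3,6-dimethylbenzoate
Product: 15 methyl 2,4-bis(benzyloxy)-5-formyl-3,6-dimethylbenzoate
Conditions: BnBr, K2CO3, DMF, 60 °C
Reagents that add atoms: benzyl bromide, BrCc1ccccc1
Why: Double Williamson etherification: in a dipolar aprotic solvent with warming both hydrogen-bonded phenols should be deprotonated and O-benzylated, and benzyl is chosen because it withstands hot hydroxide, trifluoroacetic acid and K2CO3/MeI.

Step 6
Reactants: 15 methyl 2,4-bis(benzyloxy)-5-formyl-3,6-dimethylbenzoate
Product: 16 2,4-bis(benzyloxy)-5-formyl-3,6-dimethylbenzoic acid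
Conditions: KOH, aq. DMSO, 90 °C; then aq. HCl, 0 °C
Reagents that add atoms: potassium hydroxide, [K+].[OH-]
Why: Saponification of a di-ortho-substituted benzoate with weakly solvated hydroxide in aqueous DMSO, the usual answer to hindered resorcylate esters; the aldehyde has no α hydrogen, is flanked on both sides and is deactivated by ortho and para alkoxy donors, so Cannizzaro disproportionation should not compete.

Step 7
Reactants: 16 2,4-bis(benzyloxy)-5-formyl-3,6-dimethylbenzoic acid; 11 methyl 2,4-dihydroxy-3,5,6-trimethylbenzoate
Product: 18 methyl 4-{[2,4-bis(benzyloxy)-5-formyl-3,6-dimethylbenzoyl]oxy}-2-hydroxy-3,5,6-trimethylbenzoate, via mixed anhydride 17 (not isolated)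
Conditions: (CF3CO)2O, toluene, rt
Reagents that add atoms: none
Why: Trifluoroacetic anhydride esterification of hindered acids: mixed anhydride 17 of the electron-rich di-ortho-substituted acid ionizes to a linear acylium ion that escapes the steric demand of a tetrahedral intermediate, and it should be captured by the free a4 hydroxyl and not by the a6 hydroxyl, which is tied up in a hydrogen bond to the a1 ester.

Step 8
Reactants: 18 methyl 4-{[2,4-bis(benzyloxy)-5-formyl-3,6-dimethylbenzoyl]oxy}-2-hydroxy-3,5,6-trimethylbenzoate
Product: 19 methyl 4-{[2,4-bis(benzyloxy)-5-formyl-3,6-dimethylbenzoyl]oxy}-2-methoxy-3,5,6-trimethylbenzoate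
Conditions: MeI, K2CO3, DMF, rt
Reagents that add atoms: iodomethane, CI
Why: Williamson O-methylation: the a6 hydroxyl is the only acidic group left, so no selectivity is needed, and the aryl ester should survive anhydrous carbonate because ring B bears no free phenol that could expel the aryloxide.

Step 9
Reactants: 19 methyl 4-{[2,4-bis(benzyloxy)-5-formyl-3,6-dimethylbenzoyl]oxy}-2-methoxy-3,5,6-trimethylbenzoate
Product: 20 methyl 4-[(5-formyl-2,4-dihydroxy-3,6-dimethylbenzoyl)oxy]-2-methoxy-3,5,6-trimethylbenzoate (target)
Conditions: BCl3, C6HMe5, CH2Cl2, −78 °C; then H2O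
Reagents that add atoms: none
Why: Lewis-acid debenzylation with a non-basic cation scavenger: BCl3 ionizes the two benzyl ethers, each next to a coordinating carbonyl group, at a temperature at which aryl methyl ethers and esters are inert, pentamethylbenzene traps the benzyl cation by Friedel–Crafts alkylation, and reductive conditions that could touch the aldehyde are avoided.

Compound list
1 | pentan-3-one | CCC(=O)CC | starting material
2 | acetaldehyde | CC=O | starting material
3 | 5-hydroxy-4-methylhexan-3-one (aldol, diastereomer mixture, not isolated) | CCC(=O)C(C)C(C)O | intermediate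
4 | (E)-4-methylhex-4-en-3-one | CCC(=O)/C(C)=C/C | intermediate
5 | dimethyl malonate | COC(=O)CC(=O)OC | starting material
6 | dimethyl 2-(3-methyl-4-oxohexan-2-yl)propanedioate (Michael adduct, diastereomer mixture, not isolated) | CCC(=O)C(C)C(C)C(C(=O)OC)C(=O)OC | intermediate
7 | sodium 6-(methoxycarbonyl)-2,4,5-trimethyl-3-oxocyclohex-1-en-1-olate (not isolated) | [Na+].COC(=O)C1C(C)C(C)C(=O)C(C)=C1[O-] | intermediate
8 | methyl 3,5,6-trimethyl-2,4-dioxocyclohexane-1-carboxylate (diastereomers and tautomers) | COC(=O)C1C(C)C(C)C(=O)C(C)C1=O | intermediate
9 | methyl 3-bromo-3,5,6-trimethyl-2,4-dioxocyclohexane-1-carboxylate (not isolated) | COC(=O)C1C(C)C(C)C(=O)C(C)(Br)C1=O | intermediate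
10 | methyl 1-bromo-3,5,6-trimethyl-2,4-dioxocyclohexane-1-carboxylate (not isolated) | COC(=O)C1(Br)C(C)C(C)C(=O)C(C)C1=O | intermediate
11 | methyl 2,4-dihydroxy-3,5,6-trimethylbenzoate | COC(=O)c1c(C)c(C)c(O)c(C)c1O | intermediate
12 | methyl 2,4-dihydroxy-3,6-dimethylbenzoate (atraric acid) | COC(=O)c1c(C)cc(O)c(C)c1O | starting material
13 | methyl 5-[chloro(methoxy)methyl]-2,4-dihydroxy-3,6-dimethylbenzoate (racemic, titanium-bound in the flask, not isolated) | COC(=O)c1c(C)c(C(Cl)OC)c(O)c(C)c1O | intermediate
14 | methyl 5-formyl-2,4-dihydroxy-3,6-dimethylbenzoate | COC(=O)c1c(C)c(C=O)c(O)c(C)c1O | intermediate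
15 | methyl 2,4-bis(benzyloxy)-5-formyl-3,6-dimethylbenzoate | COC(=O)c1c(C)c(C=O)c(OCc2ccccc2)c(C)c1OCc1ccccc1 | intermediate
16 | 2,4-bis(benzyloxy)-5-formyl-3,6-dimethylbenzoic acid | OC(=O)c1c(C)c(C=O)c(OCc2ccccc2)c(C)c1OCc1ccccc1 | intermediate
17 | 2,4-bis(benzyloxy)-5-formyl-3,6-dimethylbenzoic trifluoroacetic anhydride (not isolated) | O=C(OC(=O)C(F)(F)F)c1c(C)c(C=O)c(OCc2ccccc2)c(C)c1OCc1ccccc1 | intermediate
18 | methyl 4-{[2,4-bis(benzyloxy)-5-formyl-3,6-dimethylbenzoyl]oxy}-2-hydroxy-3,5,6-trimethylbenzoate | COC(=O)c1c(C)c(C)c(OC(=O)c2c(C)c(C=O)c(OCc3ccccc3)c(C)c2OCc2ccccc2)c(C)c1O | intermediate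
19 | methyl 4-{[2,4-bis(benzyloxy)-5-formyl-3,6-dimethylbenzoyl]oxy}-2-methoxy-3,5,6-trimethylbenzoate | COC(=O)c1c(C)c(C)c(OC(=O)c2c(C)c(C=O)c(OCc3ccccc3)c(C)c2OCc2ccccc2)c(C)c1OC | intermediate
20 | methyl 4-[(5-formyl-2,4-dihydroxy-3,6-dimethylbenzoyl)oxy]-2-methoxy-3,5,6-trimethylbenzoate | COC(=O)c1c(C)c(C)c(OC(=O)c2c(C)c(C=O)c(O)c(C)c2O)c(C)c1OC | target

Total step count: 9.
Longest linear sequence: 6 (steps 1, 2, 3, 7, 8, 9). The ring B branch (steps 4, 5, 6, 7, 8, 9) is equally long.

Steps most likely to fail

Step 7 (depside esterification).
- **Risk:** the a4 hydroxyl lies between two methyl groups, so it may capture the acylating species too slowly. Trifluoroacetylation of the phenol, acid-induced loss of a benzyl ether or acylation at a6 could then take over.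
- **Fallback:** the order of events is changed so that the phenol partner has a single hydroxyl and can be used as its anion. Setting out from 11, one equivalent of BnBr with K2CO3 in acetone should etherify only the unchelated a4 hydroxyl and give methyl 4-(benzyloxy)-2-hydroxy-3,5,6-trimethylbenzoate F1. MeI and K2CO3 in DMF should then give methyl 4-(benzyloxy)-2-methoxy-3,5,6-trimethylbenzoate F2. Hydrogenolysis (H2, Pd/C, EtOAc, no aldehyde being present in this series) should free methyl 4-hydroxy-2-methoxy-3,5,6-trimethylbenzoate F3. In parallel, acid 16 is turned with (COCl)2 and catalytic DMF into 2,4-bis(benzyloxy)-5-formyl-3,6-dimethylbenzoyl chloride F4. F3 is deprotonated with NaH in THF to sodium 3-methoxy-4-(methoxycarbonyl)-2,5,6-trimethylphenolate F5, and the two are combined. The product is 19, where the route is rejoined, and step 8 is no longer needed.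

Step 3 (aromatization).
- **Risk:** the halogen may stay parked on the blocked a5 carbon. HBr may also be lost toward a methyl group instead of toward the a2 hydrogen, or hot HBr may start to cleave the ester.
- **Fallback:** the oxidation is done by sulfonation and loss of sulfur dioxide instead of by halogen. Setting out from 8, Ac2O with H2SO4 in AcOH (0 to 50 °C), the known conversion of cyclic ketones and dihydroresorcinols into aryl acetates, should give methyl 2,4-diacetoxy-3,5,6-trimethylbenzoate F6. Acid-catalysed methanolysis (HCl, MeOH) should then return the route to 11.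

Step 2 (Michael–Claisen ring closure).
- **Risk:** conjugate addition to an enone substituted at both olefinic carbons is slow and reversible. Retro-addition, deconjugation or base-induced self-condensation of the enone may outrun the ring closure.
- **Fallback:** the open-chain adduct is reached with a much stronger acceptor, and the same Claisen closure of a5–a6 is kept. Setting out from 2 and 5, Knoevenagel condensation in hot Ac2O should give dimethyl 2-ethylidenepropanedioate F7. Ketone 1 is converted with LiN(i-Pr)2 in THF at −78 °C into lithium pent-2-en-3-olate F8, which should add to F7 (forming a2–a3 in place of a1–a2). Quenching with aq. NH4Cl should deliver 6 as an isolated compound, where the route is rejoined. NaOMe in refluxing MeOH then closes 6 through 7 to 8 as in step 2.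

Further compounds
F1 | step 7 | methyl 4-(benzyloxy)-2-hydroxy-3,5,6-trimethylbenzoate | COC(=O)c1c(C)c(C)c(OCc2ccccc2)c(C)c1O
F2 | step 7 | methyl 4-(benzyloxy)-2-methoxy-3,5,6-trimethylbenzoate | COC(=O)c1c(C)c(C)c(OCc2ccccc2)c(C)c1OC
F3 | step 7 | methyl 4-hydroxy-2-methoxy-3,5,6-trimethylbenzoate | COC(=O)c1c(C)c(C)c(O)c(C)c1OC
F4 | step 7 | 2,4-bis(benzyloxy)-5-formyl-3,6-dimethylbenzoyl chloride | O=C(Cl)c1c(C)c(C=O)c(OCc2ccccc2)c(C)c1OCc1ccccc1
F5 | step 7 | sodium 3-methoxy-4-(methoxycarbonyl)-2,5,6-trimethylphenolate | [Na+].COC(=O)c1c(C)c(C)c([O-])c(C)c1OC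
F6 | step 3 | methyl 2,4-diacetoxy-3,5,6-trimethylbenzoate | COC(=O)c1c(C)c(C)c(OC(C)=O)c(C)c1OC(C)=O
F7 | step 2 | dimethyl 2-ethylidenepropanedioate | CC=C(C(=O)OC)C(=O)OC
F8 | step 2 | lithium pent-2-en-3-olate (geometry without consequence) | [Li+].CC=C([O-])CC
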